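**Retrosynthetic overview**

1. Feature: ring A with O1, C7a, C3a, the C5 allyl and the C7 OMe group is a eugenol unit, and C2, C3 and C9 with ring B (4-hydroxy-3-methoxyphenyl on C2) are a feruloyl C6–C3 unit; the C9 oxygen carries a second eugenol as an aryl ether.
2. C9–O(aryl) bond: Mitsunobu etherification of the C9 alcohol (ring B phenol silylated) with eugenol; the alcohol comes from reductive removal of an N-acyl oxazolidinone at C9.
3. Dihydrofuran ring: oxidative coupling of eugenol with N-feruloyl 4-benzyl-2-oxazolidinone, first C3–C3a (feruloyl alpha carbon to the free ortho carbon of eugenol), then O1–C2 (eugenol oxygen onto the quinone methide carbon), trans.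
4. Feruloyl imide: Wittig olefination of unprotected vanillin with the acyl-oxazolidinone ylide made from 4-benzyl-2-oxazolidinone, bromoacetyl bromide and PPh3.
5. Ring order: the three benzene rings are bought; the dihydrofuran ring is the only ring formed, in the key step.

Key step: step 4

Assumption: no chelating metal is present in the coupling, so the imide is taken to react as its dipole-opposed s-cis rotamer on the face away from the benzyl group; whichever enantiomer of auxiliary 1 delivers the (2S,3S) imide is used.

**Route**

Step 1
Reactants: 1 4-benzyl-2-oxazolidinone; 2 bromoacetyl bromide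
Product: 3 4-benzyl-3-(2-bromoacetyl)oxazolidin-2-one
Conditions: n-BuLi, THF, −78 °C; then 2, −78 to 0 °C
Reagents that add atoms: none
Why: N-acylation of the lithiated oxazolidinone, in which the acyl bromide carbon is far more electrophilic than the CH2Br carbon at −78 °C, should give the bromoacetyl imide without touching the stereocentre.

Step 2
Reactants: 3 4-benzyl-3-(2-bromoacetyl)oxazolidin-2-one
Product: 5 4-benzyl-3-[2-(triphenylphosphoranylidene)acetyl]oxazolidin-2-one, via phosphonium bromide 4 (not isolated)
Conditions: PPh3, toluene, rt; then aq. Na2CO3, CH2Cl2, rt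
Reagents that add atoms: triphenylphosphine, c1ccc(cc1)P(c1ccccc1)c1ccccc1
Why: SN2 displacement of the primary alpha-bromide by PPh3 followed by deprotonation of the acidic acylmethylphosphonium salt (Wittig reagent formation) should give the carbonyl-stabilised ylide.

Step 3
Reactants: 5 4-benzyl-3-[2-(triphenylphosphoranylidene)acetyl]oxazolidin-2-one; 6 vanillin
Product: 7 4-benzyl-3-[(E)-3-(4-hydroxy-3-methoxyphenyl)prop-2-enoyl]oxazolidin-2-one (N-feruloyl oxazolidinone)
Conditions: toluene, 90 °C
Reagents that add atoms: none
Why: Wittig olefination with a carbonyl-stabilised ylide should give the (E)-enoyl imide and tolerates the free phenol of vanillin as ester-stabilised ylides do, so no protecting group is needed.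

Step 4
Reactants: 7 N-feruloyl 4-benzyl-2-oxazolidinone (the enantiomer chosen for the required face); 8 eugenol
Product: 11 4-benzyl-3-{[(2S,3S)-5-allyl-2-(4-hydroxy-3-methoxyphenyl)-7-methoxy-2,3-dihydrobenzofuran-3-yl]carbonyl}oxazolidin-2-one, via dienone quinone methide 9 (not isolated), via phenol quinone methide 10 (not isolated)
Conditions: horseradish peroxidase (cat.), 30% aq. H2O2 and 7 added slowly by syringe pump to 8 (5 equiv), 1,4-dioxane/citrate–phosphate buffer pH 4, rt
Reagents that add atoms: none
Why: The peroxidase takes one electron from each phenol; the feruloyl imide radical (spin on O, C5 and the alpha carbon) and the eugenol radical (spin on O and on its one free ortho carbon) combine alpha carbon to ortho carbon (C3–C3a) to give dienone 9, which enolises to phenol 10, and the ring A oxygen then adds to the exocyclic carbon of the ring B para-quinone methide (O1–C2) in a 5-exo-trig conjugate addition. The closest known reactions are the peroxidase/H2O2 or Ag2O dehydrodimerisation of ferulate esters and of auxiliary-bearing feruloyl imides to trans 8–5 phenylcoumarans, and the end-wise cross-coupling of cinnamyl-type radicals with 4-alkylguaiacols in lignin model chemistry. C3 is set in the radical coupling: with no chelating metal the imide should react as its ground-state rotamer (carbonyl dipoles opposed, enoyl s-cis) and be approached on the face away from the benzyl group, a modest bias, and since the (2S,3S) and (2R,3R) trans products are diastereomers the wanted one is freed from the other by chromatography or crystallisation at this stage. C2 is set in the ring closure, in which the aryl group takes the side opposite to the C3 acyl group (trans, also the more stable isomer). The step needs cross-coupling over self-coupling and carbon over oxygen coupling on eugenol: the acyl group should bring the oxidation potential of the cinnamoyl phenol close to that of a 4-alkylguaiacol, excess eugenol with slow addition of 7 and H2O2 makes a feruloyl radical meet mostly eugenol radicals, and eugenol has a single open ring carbon (para carries the allyl group, the other ortho the OMe group), while coupling at the eugenol oxygen and feruloyl dimers remain the expected by-products. The peroxidase is preferred to Ag2O because Ag2O is known to oxidise eugenol itself at the benzylic CH2 to its para-quinone methide, which would drain the excess partner.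

Step 5
Reactants: 11 (2S,3S) dihydrobenzofuran imide with free ring B phenol
Product: 12 4-benzyl-3-{[(2S,3S)-5-allyl-7-methoxy-2-(3-methoxy-4-triisopropylsilyloxyphenyl)-2,3-dihydrobenzofuran-3-yl]carbonyl}oxazolidin-2-one
Conditions: i-Pr3SiCl, imidazole, DMF, rt
Reagents that add atoms: chlorotriisopropylsilane, CC(C)[Si](Cl)(C(C)C)C(C)C
Why: Imidazole-mediated silylation of the only free hydroxyl group should give the aryl silyl ether, and imidazole is too weak a base to open the dihydrofuran by E1cB at the acidic C3–H.

Step 6
Reactants: 12 triisopropylsilyl-protected imide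
Product: 13 [(2S,3R)-5-allyl-7-methoxy-2-(3-methoxy-4-triisopropylsilyloxyphenyl)-2,3-dihydrobenzofuran-3-yl]methanol
Conditions: LiBH4, MeOH (1 equiv), THF, 0 °C
Reagents that add atoms: none
Why: Reductive cleavage of the N-acyl oxazolidinone by hydride attack at the exocyclic carbonyl should give the C9 alcohol and free the auxiliary, with C3 and C2 unchanged in space (the descriptor at C3 changes only by priority) and the terminal alkenes and the aryl silyl ether inert.

Step 7
Reactants: 13 C9 alcohol; 8 eugenol
Product: 14 (2S,3R)-5-allyl-3-[(4-allyl-2-methoxyphenoxy)methyl]-7-methoxy-2-(3-methoxy-4-triisopropylsilyloxyphenyl)-2,3-dihydrobenzofuran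
Conditions: PPh3, DIAD, THF, 0 °C to rt
Reagents that add atoms: none
Why: Mitsunobu etherification: the primary C9 alcohol is activated as its oxyphosphonium ion and displaced at CH2 in an SN2 step by eugenol (pKa about 10), which touches neither C3 nor C2, while the silyl ether keeps the ring B phenol from competing.

Step 8
Reactants: 14 silyl-protected ether
Product: 15 4-[(2S,3R)-5-allyl-3-[(4-allyl-2-methoxyphenoxy)methyl]-7-methoxy-2,3-dihydrobenzofuran-2-yl]-2-methoxyphenol (target)
Conditions: Bu4NF, AcOH, THF, 0 °C
Reagents that add atoms: none
Why: Fluoride-induced desilylation of the aryl silyl ether should free the ring B phenol, with AcOH buffering the phenoxide so that the allyl groups are not isomerised.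

**Compound list**

1 | 4-benzyl-2-oxazolidinone (one enantiomer, drawn without its configuration here and in every compound that carries it) | O=C1NC(Cc2ccccc2)CO1 | starting material
2 | bromoacetyl bromide | BrCC(Br)=O | starting material
3 | 4-benzyl-3-(2-bromoacetyl)oxazolidin-2-one | O=C(CBr)N1C(Cc2ccccc2)COC1=O | intermediate
4 | [2-(4-benzyl-2-oxooxazolidin-3-yl)-2-oxoethyl]triphenylphosphonium bromide | [Br-].O=C(C[P+](c1ccccc1)(c1ccccc1)c1ccccc1)N1C(Cc2ccccc2)COC1=O | intermediate (not isolated)
5 | 4-benzyl-3-[2-(triphenylphosphoranylidene)acetyl]oxazolidin-2-one | O=C(C=P(c1ccccc1)(c1ccccc1)c1ccccc1)N1C(Cc2ccccc2)COC1=O | intermediate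
6 | vanillin | COc1cc(C=O)ccc1O | starting material
7 | 4-benzyl-3-[(E)-3-(4-hydroxy-3-methoxyphenyl)prop-2-enoyl]oxazolidin-2-one | COc1cc(/C=C/C(=O)N2C(Cc3ccccc3)COC2=O)ccc1O | intermediate
8 | eugenol | C=CCc1ccc(O)c(OC)c1 | starting material
9 | dienone quinone methide: first C–C coupling product, ring A as 2,4-cyclohexadienone (sp3 ring carbon of undefined configuration), ring B as para-quinone methide, alpha carbon configured as C3 of 11 | O=C([C@H](C=C1C=CC(=O)C(OC)=C1)C1C=C(CC=C)C=C(OC)C1=O)N1C(Cc2ccccc2)COC1=O | intermediate (not isolated)
10 | phenol quinone methide: ring A rearomatised to the free phenol, ring B still the para-quinone methide | O=C([C@H](C=C1C=CC(=O)C(OC)=C1)c1cc(CC=C)cc(OC)c1O)N1C(Cc2ccccc2)COC1=O | intermediate (not isolated)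
11 | 4-benzyl-3-{[(2S,3S)-5-allyl-2-(4-hydroxy-3-methoxyphenyl)-7-methoxy-2,3-dihydrobenzofuran-3-yl]carbonyl}oxazolidin-2-one | O=C([C@H]2c3cc(CC=C)cc(OC)c3O[C@@H]2c2ccc(O)c(OC)c2)N1C(Cc2ccccc2)COC1=O | intermediate
12 | 4-benzyl-3-{[(2S,3S)-5-allyl-7-methoxy-2-(3-methoxy-4-triisopropylsilyloxyphenyl)-2,3-dihydrobenzofuran-3-yl]carbonyl}oxazolidin-2-one | O=C([C@H]2c3cc(CC=C)cc(OC)c3O[C@@H]2c2ccc(O[Si](C(C)C)(C(C)C)C(C)C)c(OC)c2)N1C(Cc2ccccc2)COC1=O | intermediate
13 | [(2S,3R)-5-allyl-7-methoxy-2-(3-methoxy-4-triisopropylsilyloxyphenyl)-2,3-dihydrobenzofuran-3-yl]methanol | OC[C@H]2c3cc(CC=C)cc(OC)c3O[C@@H]2c2ccc(O[Si](C(C)C)(C(C)C)C(C)C)c(OC)c2 | intermediate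
14 | (2S,3R)-5-allyl-3-[(4-allyl-2-methoxyphenoxy)methyl]-7-methoxy-2-(3-methoxy-4-triisopropylsilyloxyphenyl)-2,3-dihydrobenzofuran | C=CCc1ccc(OC[C@H]2c3cc(CC=C)cc(OC)c3O[C@@H]2c2ccc(O[Si](C(C)C)(C(C)C)C(C)C)c(OC)c2)c(OC)c1 | intermediate
15 | 4-[(2S,3R)-5-allyl-3-[(4-allyl-2-methoxyphenoxy)methyl]-7-methoxy-2,3-dihydrobenzofuran-2-yl]-2-methoxyphenol | C=CCc1ccc(OC[C@H]2c3cc(CC=C)cc(OC)c3O[C@@H]2c2ccc(O)c(OC)c2)c(OC)c1 | target

**Step count and risks**

Total step count: 8. Longest linear sequence: 8 steps (1 to 15).

Steps most likely to fail:

1. Step 4 (key step). Self-coupling of each radical, coupling through the eugenol oxygen and oxidation of the eugenol side chain may outrun the cross C–C coupling, and the remote benzyl group may discriminate the two faces only weakly. The fallback sets out from 7 and comes back at 11. Eugenol is replaced by commercial 4-bromo-2-methoxyphenol (Oc1ccc(Br)cc1OC), a para-blocked partner without benzylic hydrogen whose radical cannot go on to a quinone methide and whose higher oxidation potential should match that of 7 more closely. Oxidative coupling under the peroxidase conditions, or with Ag2O in CH2Cl2/acetone (now harmless), should give the 5-bromo dihydrobenzofuran imide F1, separated from its trans diastereomer as for 11. Stille coupling of F1 with allylSnBu3 (Pd(PPh3)4, a zerovalent palladium catalyst, toluene, 100 °C) then installs the C5 allyl group after the ring is built and gives 11.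

2. Step 7. The activated C9 oxyphosphonium ion may lose the benzylic C3 hydrogen (elimination toward the 3-methylene compound and the 3-methylbenzofuran) or be captured by the hydrazide anion faster than the weakly acidic, ortho-substituted eugenol displaces it. The fallback sets out from 13 and comes back at 14. Activation and displacement are separated: MsCl, Et3N, CH2Cl2, 0 °C should give the mesylate F2, which is displaced by preformed caesium eugenolate (8, Cs2CO3, DMF, 50 °C) in a Williamson etherification; the triisopropylsilyl ether was chosen to withstand the phenoxide.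

3. Step 6. Hydride may attack the ring carbonyl of the hindered, alpha-branched imide (ring-opened hydroxy amide), or the basic medium may open the dihydrofuran by E1cB at C3 before reduction is complete. The fallback sets out from 12 and comes back at 13. Chelation-controlled methanolysis with MeOMgBr (from MeMgBr and MeOH, THF, 0 °C) should give the methyl ester F3 and free the auxiliary, and i-Bu2AlH (CH2Cl2, −78 to 0 °C) then reduces F3 to 13.

Further compounds
F1 | step 4 | 4-benzyl-3-{[(2S,3S)-5-bromo-2-(4-hydroxy-3-methoxyphenyl)-7-methoxy-2,3-dihydrobenzofuran-3-yl]carbonyl}oxazolidin-2-one | O=C([C@H]2c3cc(Br)cc(OC)c3O[C@@H]2c2ccc(O)c(OC)c2)N1C(Cc2ccccc2)COC1=O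
F2 | step 7 | [(2S,3R)-5-allyl-7-methoxy-2-(3-methoxy-4-triisopropylsilyloxyphenyl)-2,3-dihydrobenzofuran-3-yl]methyl methanesulfonate | CS(=O)(=O)OC[C@H]2c3cc(CC=C)cc(OC)c3O[C@@H]2c2ccc(O[Si](C(C)C)(C(C)C)C(C)C)c(OC)c2
F3 | step 6 | methyl (2S,3S)-5-allyl-7-methoxy-2-(3-methoxy-4-triisopropylsilyloxyphenyl)-2,3-dihydrobenzofuran-3-carboxylate | COC(=O)[C@H]2c3cc(CC=C)cc(OC)c3O[C@@H]2c2ccc(O[Si](C(C)C)(C(C)C)C(C)C)c(OC)c2
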